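**Plan**
- Retrosynthesis: with the formate and silyl groups set aside, the C-8 methylidene is cut back to a ring-B ketone and the C-9–C-11 bond to an aldol union with a pyranone aldehyde. The C-5–C-6 and C-4–CH3 bonds are then cut together, which opens ring B to a ring-A cyclohexenone carrying an iodoethyl ketal arm on C-10.
- That enone is cut at C-4–side chain (B-alkyl Suzuki coupling) and at C-10–C-9 (Johnson–Claisen shift on (S)-3-methylcyclohex-2-enol).
- Feature used: C-5, the ring-fusion CH wedged between the quaternary carbons C-4 and C-10, is the β-carbon of the ring-A enone. A radical tethered to C-10 can reach it, and the chain-bearing α-carbon C-4 then emerges as an enolate that takes its methyl group.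
- Forward order: ring A (from 3-methylcyclohexenone) → arm and side chain attached → ring B closed and C-4 methylated in one flask → pyranone joined at C-9 → methylidene, formate, deprotection.
- Stereochemistry: C-10 from a CBS reduction relayed by the suprafacial Claisen shift; C-5 from the tether (cis fusion); C-4, C-3 and C-9 from reagent attack on the convex α face of the cis-decalin.

Key step: step 11

Remark (assumption): the stereodescriptors of the target are read as a cis-fused decalin, (3S,4R,5R,9S,10S), with 10-CH3, H-5 and 4-CH3 on one face and the C-4 chain, 3-OH and the C-9 substituent on the other.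
Conventions: terpenoid numbering (ring A = C-1 to C-5 and C-10; ring B = C-5 to C-10; C-11 = CH2 between C-9 and the pyranone). α = the face carrying the C-10 methyl group and H-5, β = the other face. Pyr = 5-(methoxycarbonyl)-2-methoxy-6-methyl-4-oxo-4H-pyran-3-yl.

**Route**

Step 1
Reactants: 1 3-methylcyclohex-2-en-1-one
Product: 2 (S)-3-methylcyclohex-2-en-1-ol
Conditions: (R)-Me-CBS (10 mol %), BH3·SMe2, THF, −20 °C
Reagents that add atoms: none
Why: Corey–Bakshi–Shibata reduction, in which the oxazaborolidine–borane complex delivers hydride 1,2 to one carbonyl face with the alkenyl carbon as the large group, so the (R)-catalyst should give the (S)-carbinol.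

Step 2
Reactants: 2 (S)-3-methylcyclohex-2-en-1-ol
Product: 3 ethyl 2-[(1S)-1-methylcyclohex-2-en-1-yl]acetate
Conditions: MeC(OEt)3, EtCO2H (cat.), 140 °C, EtOH distilled off
Reagents that add atoms: triethyl orthoacetate, CC(OCC)(OCC)OCC
Why: Johnson–Claisen rearrangement, in which the ketene acetal formed in situ shifts suprafacially, so the C–O stereocentre is exchanged for the quaternary carbon (future C-10) with the new C–C bond on the face the oxygen leaves.

Step 3
Reactants: 3 ethyl 2-[(1S)-1-methylcyclohex-2-en-1-yl]acetate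
Product: 4 N-methoxy-N-methyl-2-[(1S)-1-methylcyclohex-2-en-1-yl]acetamide
Conditions: MeNH(OMe)·HCl, i-PrMgCl, THF, −20 → 0 °C
Reagents that add atoms: N,O-dimethylhydroxylamine hydrochloride, CNOC.Cl
Why: Weinreb amide formation by aminolysis of the ester with the chloromagnesium amide, which leaves the ring alkene untouched.

Step 4
Reactants: 4 N-methoxy-N-methyl-2-[(1S)-1-methylcyclohex-2-en-1-yl]acetamide
Product: 5 1-[(1S)-1-methylcyclohex-2-en-1-yl]but-3-en-2-one
Conditions: CH2=CHMgBr, THF, 0 °C; inverse quench into cold 1 M HCl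
Reagents that add atoms: vinylmagnesium bromide, C=C[Mg]Br
Why: Weinreb ketone synthesis, in which the chelated tetrahedral adduct persists until the acidic quench, so one vinyl group is added and the released amine is protonated before it can add to the vinyl ketone.

Step 5
Reactants: 5 1-[(1S)-1-methylcyclohex-2-en-1-yl]but-3-en-2-one
Product: 7 2-(2-bromoethyl)-2-{[(1S)-1-methylcyclohex-2-en-1-yl]methyl}-1,3-dioxolane, via β-bromo ketone 6 (not isolated)
Conditions: HBr (g), CH2Cl2, 0 °C; then HOCH2CH2OH, HC(OEt)3, TsOH (cat.), rt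
Reagents that add atoms: hydrogen bromide, Br; ethylene glycol, OCCO
Why: Conjugate hydrobromination of the vinyl ketone followed by acid-catalysed dioxolane formation with orthoformate as water scavenger (the standard β-halo ketal preparation), the isolated ring alkene adding HBr far more slowly than the enone.

Step 6
Reactants: 7 2-(2-bromoethyl)-2-{[(1S)-1-methylcyclohex-2-en-1-yl]methyl}-1,3-dioxolane
Product: 8 (4S)-4-{[2-(2-bromoethyl)-1,3-dioxolan-2-yl]methyl}-4-methylcyclohex-2-en-1-one
Conditions: Rh2(cap)4 (1 mol %), t-BuOOH (70 % aq.), K2CO3, CH2Cl2, rt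
Reagents that add atoms: tert-butyl hydroperoxide, CC(C)(C)OO
Why: Dirhodium caprolactamate-catalysed allylic oxidation, in which the only allylic C–H bonds lie on the ring CH2 remote from the quaternary carbon, so the carbonyl can form only at the position that gives the 4,4-disubstituted cyclohex-2-enone.

Step 7
Reactants: 8 (4S)-4-{[2-(2-bromoethyl)-1,3-dioxolan-2-yl]methyl}-4-methylcyclohex-2-en-1-one
Product: 9 (4S)-4-{[2-(2-bromoethyl)-1,3-dioxolan-2-yl]methyl}-2-iodo-4-methylcyclohex-2-en-1-one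
Conditions: I2, pyridine, CH2Cl2, rt
Reagents that add atoms: iodine, II
Why: Johnson α-iodination of an enone (conjugate addition of pyridine, iodination of the enolate, elimination), established for 4,4-disubstituted cyclohexenones.

Step 8
Reactants: 10 2-methylbut-3-en-2-ol
Product: 11 triethyl[(2-methylbut-3-en-2-yl)oxy]silane
Conditions: TESOTf, 2,6-lutidine, CH2Cl2, 0 °C
Reagents that add atoms: triethylsilyl trifluoromethanesulfonate, CC[Si](CC)(CC)OS(=O)(=O)C(F)(F)F
Why: Silylation of a tertiary alcohol with a silyl triflate and a hindered pyridine base.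

Step 9
Reactants: 11 triethyl[(2-methylbut-3-en-2-yl)oxy]silane; 9 (4S)-4-{[2-(2-bromoethyl)-1,3-dioxolan-2-yl]methyl}-2-iodo-4-methylcyclohex-2-en-1-one
Product: 13 (4S)-4-{[2-(2-bromoethyl)-1,3-dioxolan-2-yl]methyl}-4-methyl-2-[3-methyl-3-(triethylsilyloxy)butyl]cyclohex-2-en-1-one, via alkylborane 12 (not isolated)
Conditions: 9-BBN, THF, rt; then 9, PdCl2(dppf) (5 mol %), AsPh3, Cs2CO3, DMF–H2O, rt
Reagents that add atoms: none
Why: Anti-Markovnikov hydroboration with 9-BBN followed by B-alkyl Suzuki–Miyaura coupling with an α-iodoenone, oxidative addition into the C(sp2)–I bond being much faster than into the primary C(sp3)–Br bond, which is kept.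

Step 10
Reactants: 13 (4S)-4-{[2-(2-bromoethyl)-1,3-dioxolan-2-yl]methyl}-4-methyl-2-[3-methyl-3-(triethylsilyloxy)butyl]cyclohex-2-en-1-one
Product: 14 (4S)-4-{[2-(2-iodoethyl)-1,3-dioxolan-2-yl]methyl}-4-methyl-2-[3-methyl-3-(triethylsilyloxy)butyl]cyclohex-2-en-1-one
Conditions: NaI, NaHCO3, acetone, reflux
Reagents that add atoms: sodium iodide, [Na+].[I-]
Why: Finkelstein exchange at an unhindered primary bromide, driven by precipitation of NaBr, with bicarbonate guarding ketal and silyl ether against traces of acid.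

Step 11
Reactants: 14 (4S)-4-{[2-(2-iodoethyl)-1,3-dioxolan-2-yl]methyl}-4-methyl-2-[3-methyl-3-(triethylsilyloxy)butyl]cyclohex-2-en-1-one
Product: 16 (4R,5R,10S)-8,8-ethylenedioxy-4α,10α-dimethyl-4β-[3-methyl-3-(triethylsilyloxy)butyl]-5αH-decalin-3-one, via samarium enolate 15 (not isolated)
Conditions: SmI2 (2.2 equiv), HMPA, THF, −40 → 0 °C, slow addition of 14; then MeI (excess), 0 °C → rt
Reagents that add atoms: iodomethane, CI
Why: SmI2–HMPA transfers an electron to the C–I bond, the primary radical at C-6 adds to C-5 (the β-carbon of the ring-A enone), and a second SmI2 reduces the α-keto radical at C-4 to the samarium(III) enolate 15, which MeI methylates at carbon; the closest known reaction type is the SmI2-promoted intramolecular conjugate addition of an alkyl iodide to an enone with electrophilic capture of the samarium enolate. Ring B closes in the 6-exo-trig mode. At C-5 the three-atom tether hangs from C-10 and can reach the neighbouring sp2 carbon only on its own face along the axial trajectory, so H-5 ends up cis to the angular methyl (cis-decalin). At C-4 the enolate is regiodefined by the reduction itself, and MeI should approach its convex α face, anti to the new C-5–C-6 bond and away from ring B, which puts the new methyl α and leaves the chain β. The step needs reduction of the iodide and ring closure to outrun intermolecular enone coupling, which slow addition at high dilution and the fast addition of a nucleophilic radical to an electron-poor alkene should secure, and it needs C- rather than O-alkylation, which the soft electrophile, HMPA and the absence of a proton source favour. The ketal and the silyl ether are inert to SmI2.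

Step 12
Reactants: 16 (4R,5R,10S)-8,8-ethylenedioxy-4α,10α-dimethyl-4β-[3-methyl-3-(triethylsilyloxy)butyl]-5αH-decalin-3-one
Product: 17 (3S,4R,5R,10S)-8,8-ethylenedioxy-4α,10α-dimethyl-4β-[3-methyl-3-(triethylsilyloxy)butyl]-5αH-decalin-3β-ol
Conditions: NaBH4, MeOH–THF, 0 °C → rt
Reagents that add atoms: none
Why: Borohydride reduction of a hindered ketone, in which the β face of C-3 is screened in either chair of ring A (by the syn-axial C-5–C-6 bond in one, by the axial C-4 chain in the other), so hydride should enter from the convex α face and give the 3β (3S) alcohol.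

Step 13
Reactants: 17 (3S,4R,5R,10S)-8,8-ethylenedioxy-4α,10α-dimethyl-4β-[3-methyl-3-(triethylsilyloxy)butyl]-5αH-decalin-3β-ol
Product: 18 (3S,4R,5R,10S)-3β-(tert-butyldimethylsilyloxy)-8,8-ethylenedioxy-4α,10α-dimethyl-4β-[3-methyl-3-(triethylsilyloxy)butyl]-5αH-decalin
Conditions: TBSOTf, 2,6-lutidine, CH2Cl2, −40 → 0 °C
Reagents that add atoms: tert-butyldimethylsilyl trifluoromethanesulfonate, CC(C)(C)[Si](C)(C)OS(=O)(=O)C(F)(F)F
Why: Silylation of a hindered secondary alcohol with the silyl triflate, under buffered low-temperature conditions that a ketal and a triethylsilyl ether tolerate.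

Step 14
Reactants: 18 (3S,4R,5R,10S)-3β-(tert-butyldimethylsilyloxy)-8,8-ethylenedioxy-4α,10α-dimethyl-4β-[3-methyl-3-(triethylsilyloxy)butyl]-5αH-decalin
Product: 19 (3S,4R,5R,10S)-3β-(tert-butyldimethylsilyloxy)-4α,10α-dimethyl-4β-[3-methyl-3-(triethylsilyloxy)butyl]-5αH-decalin-8-one
Conditions: PPTS (cat.), acetone–H2O, 45 °C
Reagents that add atoms: water, O
Why: Mild acid-catalysed hydrolysis of the dioxolane, under which a hindered secondary TBS ether and a tertiary TES ether are expected to persist.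

Step 15
Reactants: 19 (3S,4R,5R,10S)-3β-(tert-butyldimethylsilyloxy)-4α,10α-dimethyl-4β-[3-methyl-3-(triethylsilyloxy)butyl]-5αH-decalin-8-one
Product: 20 (3S,4R,5R,10S)-3β-(tert-butyldimethylsilyloxy)-4α,10α-dimethyl-4β-[3-methyl-3-(triethylsilyloxy)butyl]-5αH-decal-6-en-8-one
Conditions: IBX, DMSO–PhF, 70 °C
Reagents that add atoms: none
Why: IBX dehydrogenation of a ketone to the enone, where the quaternary C-10 allows unsaturation only between C-6 and C-7, so the regiochemistry is fixed by the substrate and C-7 is removed as an enolisable position.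

Step 16
Reactants: 21 methyl acetoacetate; 22 malonyl dichloride
Product: 23 methyl 4-hydroxy-2-methyl-6-oxo-6H-pyran-3-carboxylate
Conditions: CH2Cl2, rt → 40 °C, N2 sweep to remove HCl
Reagents that add atoms: none
Why: C-acylation of the β-keto ester enol by the diacid chloride followed by lactonisation of the enol oxygen onto the second acid chloride, the classical malonyl chloride route to 4-hydroxy-2-pyranones.

Step 17
Reactants: 23 methyl 4-hydroxy-2-methyl-6-oxo-6H-pyran-3-carboxylate
Product: 24 methyl 4-hydroxy-5-iodo-2-methyl-6-oxo-6H-pyran-3-carboxylate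
Conditions: NIS, MeCN, rt
Reagents that add atoms: N-iodosuccinimide, O=C1CCC(=O)N1I
Why: Electrophilic iodination at the only free ring carbon, the nucleophilic α-carbon of the enolised β-dicarbonyl unit of a 4-hydroxy-2-pyranone.

Step 18
Reactants: 24 methyl 4-hydroxy-5-iodo-2-methyl-6-oxo-6H-pyran-3-carboxylate
Product: 25 methyl 5-iodo-6-methoxy-2-methyl-4-oxo-4H-pyran-3-carboxylate
Conditions: MeOTf, CH2Cl2, rt; aq. NaHCO3 work-up
Reagents that add atoms: methyl trifluoromethanesulfonate, COS(=O)(=O)C(F)(F)F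
Why: O-methylation of a 4-hydroxy-2-pyranone with a hard methylating agent occurs at the lactone carbonyl oxygen and gives the 2-methoxy-4-pyranone, the 4-OH being held in a hydrogen bond to the neighbouring ester.

Step 19
Reactants: 25 methyl 5-iodo-6-methoxy-2-methyl-4-oxo-4H-pyran-3-carboxylate
Product: 27 methyl 5-formyl-6-methoxy-2-methyl-4-oxo-4H-pyran-3-carboxylate, via pyranylmagnesium chloride 26 (not isolated)
Conditions: i-PrMgCl·LiCl, THF, −60 °C; DMF, −60 → 0 °C; aq. citric acid
Reagents that add atoms: N,N-dimethylformamide, CN(C)C=O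
Why: Iodine–magnesium exchange with the turbo-Grignard reagent at low temperature tolerates the ester and the ring carbonyl, and the alkenylmagnesium species is formylated by DMF (Bouveault formylation).

Step 20
Reactants: 20 (3S,4R,5R,10S)-3β-(tert-butyldimethylsilyloxy)-4α,10α-dimethyl-4β-[3-methyl-3-(triethylsilyloxy)butyl]-5αH-decal-6-en-8-one; 27 methyl 5-formyl-6-methoxy-2-methyl-4-oxo-4H-pyran-3-carboxylate
Product: 29 9-[hydroxy(Pyr)methyl] derivative of 20 (mixture of C-9 and C-11 diastereomers), via lithium dienolate 28 (not isolated)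
Conditions: LDA, THF, −78 °C; then 27, −78 °C; aq. NH4Cl quench
Reagents that add atoms: none
Why: Kinetic deprotonation of the enone at its α′ carbon C-9 (C-7 is now sp2) gives the cross-conjugated lithium dienolate, which undergoes aldol addition to the aldehyde, and the two new stereocentres are erased in the next step.

Step 21
Reactants: 29 9-[hydroxy(Pyr)methyl] derivative of 20
Product: 31 9-(Pyr-methylidene) derivative of 20 (9(11)-ene; either alkene geometry), via mesylate 30 (not isolated)
Conditions: MsCl, Et3N, CH2Cl2, 0 °C; then DBU, rt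
Reagents that add atoms: none
Why: Mesylation of the β-hydroxy ketone and E1cB elimination with DBU give the exocyclic enone, and either alkene geometry serves the next step.

Step 22
Reactants: 31 9-(Pyr-methylidene) derivative of 20
Product: 32 (3S,4R,5R,9R,10R)-3β-(tert-butyldimethylsilyloxy)-4α,10α-dimethyl-4β-[3-methyl-3-(triethylsilyloxy)butyl]-9β-(Pyr-methyl)-5αH-decalin-8-one
Conditions: H2 (1 atm), 10 % Pd/C, EtOAc, rt
Reagents that add atoms: none
Why: Heterogeneous hydrogenation saturates the C-6=C-7 and the exocyclic C-9=C-11 bonds of the cross-conjugated dienone, hydrogen should reach C-9 from the convex α face opposite ring A so that the pyranonylmethyl group ends up β (trans to the angular methyl), and the fully substituted pyranone double bonds are not reduced.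

Step 23
Reactants: 32 (3S,4R,5R,9R,10R)-3β-(tert-butyldimethylsilyloxy)-4α,10α-dimethyl-4β-[3-methyl-3-(triethylsilyloxy)butyl]-9β-(Pyr-methyl)-5αH-decalin-8-one
Product: 33 (3S,4R,5R,9S,10S)-3β-(tert-butyldimethylsilyloxy)-4α,10α-dimethyl-8-methylidene-4β-[3-methyl-3-(triethylsilyloxy)butyl]-9β-(Pyr-methyl)-5αH-decalin
Conditions: Zn, CH2Br2, TiCl4, THF–CH2Cl2, 0 °C → rt
Reagents that add atoms: dibromomethane, BrCBr
Why: Lombardo–Takai methylenation, a non-basic zinc–titanium methylene reagent that converts hindered enolisable ketones without epimerising C-9 and leaves the ester and the pyranone carbonyl alone.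

Step 24
Reactants: 33 (3S,4R,5R,9S,10S)-3β-(tert-butyldimethylsilyloxy)-4α,10α-dimethyl-8-methylidene-4β-[3-methyl-3-(triethylsilyloxy)butyl]-9β-(Pyr-methyl)-5αH-decalin
Product: 34 (3S,4R,5R,9S,10S)-3β-(tert-butyldimethylsilyloxy)-4β-(3-hydroxy-3-methylbutyl)-4α,10α-dimethyl-8-methylidene-9β-(Pyr-methyl)-5αH-decalin
Conditions: HF·pyridine, pyridine, THF, 0 °C
Reagents that add atoms: none
Why: Buffered HF·pyridine cleaves the triethylsilyl ether much faster than the hindered secondary TBS ether.

Step 25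
Reactants: 34 (3S,4R,5R,9S,10S)-3β-(tert-butyldimethylsilyloxy)-4β-(3-hydroxy-3-methylbutyl)-4α,10α-dimethyl-8-methylidene-9β-(Pyr-methyl)-5αH-decalin
Product: 35 (3S,4R,5R,9S,10S)-3β-(tert-butyldimethylsilyloxy)-4β-[3-(formyloxy)-3-methylbutyl]-4α,10α-dimethyl-8-methylidene-9β-(Pyr-methyl)-5αH-decalin
Conditions: HCO2H/Ac2O (premixed), pyridine, 0 °C → rt
Reagents that add atoms: acetic formic anhydride, CC(=O)OC=O
Why: Formylation of the tertiary alcohol with acetic formic anhydride, which transfers the formyl group selectively, the only other hydroxyl being silylated.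

Step 26
Reactants: 35 (3S,4R,5R,9S,10S)-3β-(tert-butyldimethylsilyloxy)-4β-[3-(formyloxy)-3-methylbutyl]-4α,10α-dimethyl-8-methylidene-9β-(Pyr-methyl)-5αH-decalin
Product: 36 (3S,4R,5R,9S,10S)-4β-[3-(formyloxy)-3-methylbutyl]-4α,10α-dimethyl-8-methylidene-9β-(Pyr-methyl)-5αH-decalin-3β-ol (CNP0292250.1)
Conditions: HF·pyridine, THF, rt
Reagents that add atoms: none
Why: Fluoride cleavage of the TBS ether under mildly acidic, non-nucleophilic conditions that should spare the tertiary formate, the exocyclic alkene and the methoxypyranone.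

**Compound list**
1 | 3-methylcyclohex-2-en-1-one | CC1=CC(=O)CCC1 | starting material
2 | (S)-3-methylcyclohex-2-en-1-ol | O[C@@H]1C=C(C)CCC1 | intermediate
3 | ethyl 2-[(1S)-1-methylcyclohex-2-en-1-yl]acetate | C1CC[C@@](C)(CC(=O)OCC)C=C1 | intermediate
4 | N-methoxy-N-methyl-2-[(1S)-1-methylcyclohex-2-en-1-yl]acetamide | C1CC[C@@](C)(CC(=O)N(C)OC)C=C1 | intermediate
5 | 1-[(1S)-1-methylcyclohex-2-en-1-yl]but-3-en-2-one | C1CC[C@@](C)(CC(=O)C=C)C=C1 | intermediate
6 | 4-bromo-1-[(1S)-1-methylcyclohex-2-en-1-yl]butan-2-one | C1CC[C@@](C)(CC(=O)CCBr)C=C1 | intermediate (not isolated)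
7 | 2-(2-bromoethyl)-2-{[(1S)-1-methylcyclohex-2-en-1-yl]methyl}-1,3-dioxolane | C1CC[C@@](C)(CC2(OCCO2)CCBr)C=C1 | intermediate
8 | (4S)-4-{[2-(2-bromoethyl)-1,3-dioxolan-2-yl]methyl}-4-methylcyclohex-2-en-1-one | O=C1CC[C@@](C)(CC2(OCCO2)CCBr)C=C1 | intermediate
9 | (4S)-4-{[2-(2-bromoethyl)-1,3-dioxolan-2-yl]methyl}-2-iodo-4-methylcyclohex-2-en-1-one | O=C1CC[C@@](C)(CC2(OCCO2)CCBr)C=C1I | intermediate
10 | 2-methylbut-3-en-2-ol | C=CC(C)(C)O | starting material
11 | triethyl[(2-methylbut-3-en-2-yl)oxy]silane | C=CC(C)(C)O[Si](CC)(CC)CC | intermediate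
12 | 9-[3-methyl-3-(triethylsilyloxy)butyl]-9-borabicyclo[3.3.1]nonane | CC(C)(CCB1C2CCCC1CCC2)O[Si](CC)(CC)CC | intermediate (not isolated)
13 | (4S)-4-{[2-(2-bromoethyl)-1,3-dioxolan-2-yl]methyl}-4-methyl-2-[3-methyl-3-(triethylsilyloxy)butyl]cyclohex-2-en-1-one | O=C1CC[C@@](C)(CC2(OCCO2)CCBr)C=C1CCC(C)(C)O[Si](CC)(CC)CC | intermediate
14 | (4S)-4-{[2-(2-iodoethyl)-1,3-dioxolan-2-yl]methyl}-4-methyl-2-[3-methyl-3-(triethylsilyloxy)butyl]cyclohex-2-en-1-one | O=C1CC[C@@](C)(CC2(OCCO2)CCI)C=C1CCC(C)(C)O[Si](CC)(CC)CC | intermediate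
15 | diiodosamarium(III) 8,8-ethylenedioxy-10α-methyl-4-[3-methyl-3-(triethylsilyloxy)butyl]-5αH-decal-3-en-3-olate (cis-fused) | O1CCOC12CC[C@H]3C(CCC(C)(C)O[Si](CC)(CC)CC)=C(O[Sm](I)I)CC[C@@]3(C)C2 | intermediate (not isolated)
16 | (4R,5R,10S)-8,8-ethylenedioxy-4α,10α-dimethyl-4β-[3-methyl-3-(triethylsilyloxy)butyl]-5αH-decalin-3-one | O1CCOC12CC[C@H]3[C@@](C)(CCC(C)(C)O[Si](CC)(CC)CC)C(=O)CC[C@@]3(C)C2 | intermediate
17 | (3S,4R,5R,10S)-8,8-ethylenedioxy-4α,10α-dimethyl-4β-[3-methyl-3-(triethylsilyloxy)butyl]-5αH-decalin-3β-ol | O1CCOC12CC[C@H]3[C@@](C)(CCC(C)(C)O[Si](CC)(CC)CC)[C@@H](O)CC[C@@]3(C)C2 | intermediate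
18 | (3S,4R,5R,10S)-3β-(tert-butyldimethylsilyloxy)-8,8-ethylenedioxy-4α,10α-dimethyl-4β-[3-methyl-3-(triethylsilyloxy)butyl]-5αH-decalin | O1CCOC12CC[C@H]3[C@@](C)(CCC(C)(C)O[Si](CC)(CC)CC)[C@@H](O[Si](C)(C)C(C)(C)C)CC[C@@]3(C)C2 | intermediate
19 | (3S,4R,5R,10S)-3β-(tert-butyldimethylsilyloxy)-4α,10α-dimethyl-4β-[3-methyl-3-(triethylsilyloxy)butyl]-5αH-decalin-8-one | O=C1CC[C@H]2[C@@](C)(CCC(C)(C)O[Si](CC)(CC)CC)[C@@H](O[Si](C)(C)C(C)(C)C)CC[C@@]2(C)C1 | intermediate
20 | (3S,4R,5R,10S)-3β-(tert-butyldimethylsilyloxy)-4α,10α-dimethyl-4β-[3-methyl-3-(triethylsilyloxy)butyl]-5αH-decal-6-en-8-one | O=C1C=C[C@H]2[C@@](C)(CCC(C)(C)O[Si](CC)(CC)CC)[C@@H](O[Si](C)(C)C(C)(C)C)CC[C@@]2(C)C1 | intermediate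
21 | methyl acetoacetate | COC(=O)CC(C)=O | starting material
22 | malonyl dichloride | O=C(Cl)CC(Cl)=O | starting material
23 | methyl 4-hydroxy-2-methyl-6-oxo-6H-pyran-3-carboxylate | COC(=O)C1=C(C)OC(=O)C=C1O | intermediate
24 | methyl 4-hydroxy-5-iodo-2-methyl-6-oxo-6H-pyran-3-carboxylate | COC(=O)C1=C(C)OC(=O)C(I)=C1O | intermediate
25 | methyl 5-iodo-6-methoxy-2-methyl-4-oxo-4H-pyran-3-carboxylate | COC(=O)c1c(C)oc(OC)c(I)c1=O | intermediate
26 | [5-(methoxycarbonyl)-2-methoxy-6-methyl-4-oxo-4H-pyran-3-yl]magnesium chloride | COC(=O)c1c(C)oc(OC)c([Mg]Cl)c1=O | intermediate (not isolated)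
27 | methyl 5-formyl-6-methoxy-2-methyl-4-oxo-4H-pyran-3-carboxylate | COC(=O)c1c(C)oc(OC)c(C=O)c1=O | intermediate
28 | lithium 6,8-dien-8-olate of 20 (cross-conjugated dienolate) | [Li]OC=1C=C[C@H]2[C@@](C)(CCC(C)(C)O[Si](CC)(CC)CC)[C@@H](O[Si](C)(C)C(C)(C)C)CC[C@@]2(C)C=1 | intermediate (not isolated)
29 | 9-[hydroxy(Pyr)methyl] derivative of 20, mixture of C-9 and C-11 diastereomers | O=C1C=C[C@H]2[C@@](C)(CCC(C)(C)O[Si](CC)(CC)CC)[C@@H](O[Si](C)(C)C(C)(C)C)CC[C@@]2(C)C1C(O)c1c(OC)oc(C)c(C(=O)OC)c1=O | intermediate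
30 | 11-methanesulfonate of 29 | O=C1C=C[C@H]2[C@@](C)(CCC(C)(C)O[Si](CC)(CC)CC)[C@@H](O[Si](C)(C)C(C)(C)C)CC[C@@]2(C)C1C(OS(C)(=O)=O)c1c(OC)oc(C)c(C(=O)OC)c1=O | intermediate (not isolated)
31 | 9-(Pyr-methylidene) derivative of 20 (6,9(11)-dien-8-one, alkene geometry not specified) | O=C1C=C[C@H]2[C@@](C)(CCC(C)(C)O[Si](CC)(CC)CC)[C@@H](O[Si](C)(C)C(C)(C)C)CC[C@@]2(C)C1=Cc1c(OC)oc(C)c(C(=O)OC)c1=O | intermediate
32 | (3S,4R,5R,9R,10R)-3β-(tert-butyldimethylsilyloxy)-4α,10α-dimethyl-4β-[3-methyl-3-(triethylsilyloxy)butyl]-9β-(Pyr-methyl)-5αH-decalin-8-one | O=C1CC[C@H]2[C@@](C)(CCC(C)(C)O[Si](CC)(CC)CC)[C@@H](O[Si](C)(C)C(C)(C)C)CC[C@@]2(C)[C@H]1Cc1c(OC)oc(C)c(C(=O)OC)c1=O | intermediate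
33 | (3S,4R,5R,9S,10S)-3β-(tert-butyldimethylsilyloxy)-4α,10α-dimethyl-8-methylidene-4β-[3-methyl-3-(triethylsilyloxy)butyl]-9β-(Pyr-methyl)-5αH-decalin | C=C1CC[C@H]2[C@@](C)(CCC(C)(C)O[Si](CC)(CC)CC)[C@@H](O[Si](C)(C)C(C)(C)C)CC[C@@]2(C)[C@H]1Cc1c(OC)oc(C)c(C(=O)OC)c1=O | intermediate
34 | (3S,4R,5R,9S,10S)-3β-(tert-butyldimethylsilyloxy)-4β-(3-hydroxy-3-methylbutyl)-4α,10α-dimethyl-8-methylidene-9β-(Pyr-methyl)-5αH-decalin | C=C1CC[C@H]2[C@@](C)(CCC(C)(C)O)[C@@H](O[Si](C)(C)C(C)(C)C)CC[C@@]2(C)[C@H]1Cc1c(OC)oc(C)c(C(=O)OC)c1=O | intermediate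
35 | (3S,4R,5R,9S,10S)-3β-(tert-butyldimethylsilyloxy)-4β-[3-(formyloxy)-3-methylbutyl]-4α,10α-dimethyl-8-methylidene-9β-(Pyr-methyl)-5αH-decalin | C=C1CC[C@H]2[C@@](C)(CCC(C)(C)OC=O)[C@@H](O[Si](C)(C)C(C)(C)C)CC[C@@]2(C)[C@H]1Cc1c(OC)oc(C)c(C(=O)OC)c1=O | intermediate
36 | (3S,4R,5R,9S,10S)-4β-[3-(formyloxy)-3-methylbutyl]-4α,10α-dimethyl-8-methylidene-9β-(Pyr-methyl)-5αH-decalin-3β-ol (CNP0292250.1) | C=C1CC[C@H]2[C@@](C)(CCC(C)(C)OC=O)[C@@H](O)CC[C@@]2(C)[C@H]1Cc1c(OC)oc(C)c(C(=O)OC)c1=O | target

**Step count and risks**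
Total step count: 26. Longest linear sequence: 21 steps (steps 1–7, 9–15, 20–26). Side branches: step 8 (one step) and steps 16–19 (four steps).

Steps most likely to fail:

Step 11. The samarium(III) enolate 15 is a weak nucleophile. C-methylation may lag behind protonation on work-up or O-methylation, and MeI may not discriminate fully between the two enolate faces. Fallback: starting from 14, the SmI2–HMPA cyclisation is run as before, but the enolate is silylated with TMSCl and the regiodefined trimethylsilyl enol ether F1 is isolated. MeLi in THF at 0 °C then releases the lithium enolate F2, which is methylated with MeI in THF–DMPU at −78 °C and returns to 16.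

Step 20. Deprotonation and addition at the neopentyl α′ carbon may be slow. The basic dienolate may also attack C-6 of the pyranone ring in 27 (the carbon that bears the methoxy group) with loss of methoxide, or the aldolate may revert. Fallback: enone 20 is converted with LDA and TMSCl into the 8-trimethylsilyloxy-6,8-diene F3, which is combined with aldehyde 27 and BF3·OEt2 in CH2Cl2 at −78 °C (Mukaiyama aldol addition) and comes back at 29. The Lewis acid activates the formyl group and no basic enolate is present.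

Step 22. Hydrogen may be delivered to C-9 with poor facial selectivity, or the hindered exocyclic alkene next to the quaternary C-10 may be reduced sluggishly. Fallback: the carbon substituent is introduced on the open face instead of the hydrogen. Aldehyde 27 is reduced with NaBH4 (MeOH, −20 °C) to the hydroxymethylpyranone F4, which CBr4/PPh3 converts into the bromomethylpyranone F5. Lithium dienolate 28 (from 20 and LDA) is alkylated with F5 to give the 9-(Pyr-methyl) enone F6, and hydrogenation of the C-6=C-7 bond (H2, Pd/C, EtOAc) rejoins the route at 32. This path is taken if the hydrogenation shows the β face of C-9 to be the accessible one.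

Further compounds
F1 | step 11 | 8,8-ethylenedioxy-10α-methyl-4-[3-methyl-3-(triethylsilyloxy)butyl]-3-(trimethylsilyloxy)-5αH-decal-3-ene (cis-fused) | O1CCOC12CC[C@H]3C(CCC(C)(C)O[Si](CC)(CC)CC)=C(O[Si](C)(C)C)CC[C@@]3(C)C2
F2 | step 11 | lithium 8,8-ethylenedioxy-10α-methyl-4-[3-methyl-3-(triethylsilyloxy)butyl]-5αH-decal-3-en-3-olate (cis-fused) | O1CCOC12CC[C@H]3C(CCC(C)(C)O[Si](CC)(CC)CC)=C(O[Li])CC[C@@]3(C)C2
F3 | step 20 | 8-(trimethylsilyloxy)-6,8-diene derived from 20 | C[Si](C)(C)OC=1C=C[C@H]2[C@@](C)(CCC(C)(C)O[Si](CC)(CC)CC)[C@@H](O[Si](C)(C)C(C)(C)C)CC[C@@]2(C)C=1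
F4 | step 22 | methyl 5-(hydroxymethyl)-6-methoxy-2-methyl-4-oxo-4H-pyran-3-carboxylate | COC(=O)c1c(C)oc(OC)c(CO)c1=O
F5 | step 22 | methyl 5-(bromomethyl)-6-methoxy-2-methyl-4-oxo-4H-pyran-3-carboxylate | COC(=O)c1c(C)oc(OC)c(CBr)c1=O
F6 | step 22 | 3β-(tert-butyldimethylsilyloxy)-4α,10α-dimethyl-4β-[3-methyl-3-(triethylsilyloxy)butyl]-9β-(Pyr-methyl)-5αH-decal-6-en-8-one | O=C1C=C[C@H]2[C@@](C)(CCC(C)(C)O[Si](CC)(CC)CC)[C@@H](O[Si](C)(C)C(C)(C)C)CC[C@@]2(C)[C@H]1Cc1c(OC)oc(C)c(C(=O)OC)c1=O
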